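The dihydropyranone ring C of the flavanone half is opened at the bond between C3 (the CH2) and the C4 carbonyl carbon, so that the ring is closed at carbon and not at O1. Because C4 sits on ring A ortho to O1, and C2 carries both O1 and the B-ring aryl, the flavanone is an isomer of a 2-(1-arylvinyloxy)benzaldehyde. An enantioselective rhodium-catalysed intramolecular hydroacylation adds the formyl C–H across that enol-ether double bond: it forms C3–C4, closes ring C and sets (2S) in one operation. The achiral precursor already holds the complete flavone half, attached by Suzuki coupling, and its vinyl ether comes from a Mitsunobu etherification followed by elimination.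

Key step: step 7

Assumption: DTBM-SEGPHOS is used as whichever ligand antipode leads to (2S) in step 7 (the first run settles the choice), and the biaryl axis is taken as configurationally labile, as the target is drawn without an axial descriptor.

Step 1
Reactants: 1 5,7-dimethoxy-2-(4-methoxyphenyl)-4H-chromen-4-one (apigenin trimethyl ether)
Product: 2 8-iodo-5,7-dimethoxy-2-(4-methoxyphenyl)-4H-chromen-4-one
Conditions: I2, AgO2CCF3, CH2Cl2, 0 °C → rt, dark
Reagents that add atoms: iodine, II
Why: Electrophilic aromatic iodination, which with the 5-oxygen alkylated should go to C8 of ring A (between the 7-methoxy group and O1) and not to C6 (flanked by two methoxy groups), as is known for 5,7-di-O-alkylflavones.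

Step 2
Reactants: 3 4-(benzyloxy)-3-bromobenzaldehyde
Product: 4 1-(benzyloxy)-2-bromo-4-ethenylbenzene
Conditions: Ph3PCH3Br, KOtBu, THF, 0 °C → rt
Reagents that add atoms: methyltriphenylphosphonium bromide, C[P+](c1ccccc1)(c1ccccc1)c1ccccc1.[Br-]
Why: Wittig methylenation of a non-enolisable aryl aldehyde; the aryl bromide and the benzyl ether are inert to the ylide.

Step 3
Reactants: 4 1-(benzyloxy)-2-bromo-4-ethenylbenzene
Product: 5 racemic 1-[4-(benzyloxy)-3-bromophenyl]-2-bromoethan-1-ol
Conditions: NBS, acetone–H2O, 0 °C → rt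
Reagents that add atoms: N-bromosuccinimide, O=C1CCC(=O)N1Br; water, O
Why: Bromohydrin formation, in which water opens the bromonium ion at the benzylic carbon (Markovnikov sense) because the para benzyloxy group stabilises positive charge there.

Step 4
Reactants: 5 racemic 1-[4-(benzyloxy)-3-bromophenyl]-2-bromoethan-1-ol; 6 2-hydroxy-4,6-dimethoxybenzaldehyde
Product: 7 racemic 2-{1-[4-(benzyloxy)-3-bromophenyl]-2-bromoethoxy}-4,6-dimethoxybenzaldehyde
Conditions: PPh3, DIAD, THF, 0 °C → rt
Reagents that add atoms: none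
Why: Mitsunobu etherification, in which the acidic salicylaldehyde-type phenol displaces the benzylic alkoxyphosphonium ion; the configuration of this centre does not matter because it becomes sp2 in step 5.

Step 5
Reactants: 7 racemic 2-{1-[4-(benzyloxy)-3-bromophenyl]-2-bromoethoxy}-4,6-dimethoxybenzaldehyde
Product: 8 2-({1-[4-(benzyloxy)-3-bromophenyl]ethenyl}oxy)-4,6-dimethoxybenzaldehyde
Conditions: KOtBu, THF, 0 °C → rt; chromatography on Et3N-deactivated silica
Reagents that add atoms: none
Why: E2 dehydrobromination of a 2-bromoethyl aryl ether (the classical entry to aryl vinyl ethers), in which the only β-hydrogen is the benzylic α-oxygenated one, so the 1,1-disubstituted enol ether is the only possible alkene; the aldehyde has no α-hydrogen.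

Step 6
Reactants: 8 2-({1-[4-(benzyloxy)-3-bromophenyl]ethenyl}oxy)-4,6-dimethoxybenzaldehyde; 2 8-iodo-5,7-dimethoxy-2-(4-methoxyphenyl)-4H-chromen-4-one
Product: 10 2-[(1-{4-(benzyloxy)-3-[5,7-dimethoxy-2-(4-methoxyphenyl)-4-oxo-4H-chromen-8-yl]phenyl}ethenyl)oxy]-4,6-dimethoxybenzaldehyde, via pinacol boronate 9 (not isolated)
Conditions: B2pin2, Pd(dppf)Cl2, KOAc, 1,4-dioxane, 90 °C; then 2, Pd(OAc)2, SPhos, K3PO4, H2O, 90 °C
Reagents that add atoms: bis(pinacolato)diboron, CC1(C)OB(OC1(C)C)B1OC(C)(C)C(C)(C)O1 (boron of 9 only)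
Why: Miyaura borylation of the aryl bromide followed in the same flask by Suzuki–Miyaura coupling with the C8 iodide, a tri-ortho-substituted biaryl union of the kind used for 3',8''-linked biflavones and helped here by the bulky biarylphosphine; the aldehyde and the enol ether tolerate the mild bases.

Step 7
Reactants: 10 2-[(1-{4-(benzyloxy)-3-[5,7-dimethoxy-2-(4-methoxyphenyl)-4-oxo-4H-chromen-8-yl]phenyl}ethenyl)oxy]-4,6-dimethoxybenzaldehyde
Product: 11 8-{2-(benzyloxy)-5-[(2S)-5,7-dimethoxy-4-oxo-3,4-dihydro-2H-chromen-2-yl]phenyl}-5,7-dimethoxy-2-(4-methoxyphenyl)-4H-chromen-4-one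
Conditions: [Rh(cod)Cl]2 (2.5 mol %), DTBM-SEGPHOS (5.5 mol %; ligand antipode chosen for 2S), Na[B(3,5-(CF3)2C6H3)4] (6 mol %), degassed 1,4-dioxane, 80 °C
Reagents that add atoms: none
Why: Proposed new method: the cationic monovalent rhodium bisphosphine complex should insert into the formyl C–H bond to give an acyl rhodium hydride (trivalent rhodium) held by the ortho methoxy oxygen, the enol-ether alkene then inserts into Rh–H with hydride going to the oxygen- and aryl-bearing carbon (the future C2) and rhodium to the terminal CH2, and C–C reductive elimination from the seven-membered acyl alkyl rhodacycle forms the C3–C4 bond. The closest known reaction type is the enantioselective rhodium-catalysed intramolecular hydroacylation of 2-(2-substituted allyl)benzaldehydes to 3-substituted tetralones and of N-(1-substituted vinyl)indole-2-carbaldehydes; a 1-arylvinyl aryl ether has not served as the alkene, hence the label. Ring C of the flavanone is closed in a formal 6-endo-trig mode with respect to the vinyl ether (acyl carbon to the terminal alkene carbon). The single stereocentre C2 is set in the hydride insertion by catalyst control, the axially chiral ligand selecting the alkene face that gives (2S). The step needs six-ring over five-ring closure, which the substrate secures because the opposite insertion would place rhodium on a fully substituted benzylic carbon, and it needs hydroacylation to outrun decarbonylation, which methoxy chelation and the absence of allylic hydrogens (no alkene isomerisation) favour. The trisubstituted flavone enone, the aryl methyl ethers and the benzyl ether are expected to be spectators.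

Step 8
Reactants: 11 8-{2-(benzyloxy)-5-[(2S)-5,7-dimethoxy-4-oxo-3,4-dihydro-2H-chromen-2-yl]phenyl}-5,7-dimethoxy-2-(4-methoxyphenyl)-4H-chromen-4-one
Product: 12 5-hydroxy-8-{2-hydroxy-5-[(2S)-5-hydroxy-7-methoxy-4-oxo-3,4-dihydro-2H-chromen-2-yl]phenyl}-7-methoxy-2-(4-methoxyphenyl)-4H-chromen-4-one
Conditions: BCl3, C6HMe5, CH2Cl2, −78 → 0 °C; then MeOH, H2O (neutral work-up)
Reagents that add atoms: none
Why: Chelation-controlled ether cleavage, in which BCl3 bound to each carbonyl removes only the two peri (C5) methyl groups and cleaves the benzyl ether with pentamethylbenzene as cation scavenger, while the non-chelated 7-, 7''- and 4'''-methyl ethers should stay and no base touches the C2 centre.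

Compound list
1 | 5,7-dimethoxy-2-(4-methoxyphenyl)-4H-chromen-4-one | COc1ccc(-c2cc(=O)c3c(OC)cc(OC)cc3o2)cc1 | starting material
2 | 8-iodo-5,7-dimethoxy-2-(4-methoxyphenyl)-4H-chromen-4-one | COc1ccc(-c2cc(=O)c3c(OC)cc(OC)c(I)c3o2)cc1 | intermediate
3 | 4-(benzyloxy)-3-bromobenzaldehyde | O=Cc1ccc(OCc2ccccc2)c(Br)c1 | starting material
4 | 1-(benzyloxy)-2-bromo-4-ethenylbenzene | C=Cc1ccc(OCc2ccccc2)c(Br)c1 | intermediate
5 | racemic 1-[4-(benzyloxy)-3-bromophenyl]-2-bromoethan-1-ol | OC(CBr)c1ccc(OCc2ccccc2)c(Br)c1 | intermediate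
6 | 2-hydroxy-4,6-dimethoxybenzaldehyde | COc1cc(O)c(C=O)c(OC)c1 | starting material
7 | racemic 2-{1-[4-(benzyloxy)-3-bromophenyl]-2-bromoethoxy}-4,6-dimethoxybenzaldehyde | COc1cc(OC)c(C=O)c(OC(CBr)c2ccc(OCc3ccccc3)c(Br)c2)c1 | intermediate
8 | 2-({1-[4-(benzyloxy)-3-bromophenyl]ethenyl}oxy)-4,6-dimethoxybenzaldehyde | COc1cc(OC)c(C=O)c(OC(=C)c2ccc(OCc3ccccc3)c(Br)c2)c1 | intermediate
9 | 2-({1-[4-(benzyloxy)-3-(4,4,5,5-tetramethyl-1,3,2-dioxaborolan-2-yl)phenyl]ethenyl}oxy)-4,6-dimethoxybenzaldehyde | COc1cc(OC)c(C=O)c(OC(=C)c2ccc(OCc3ccccc3)c(B4OC(C)(C)C(C)(C)O4)c2)c1 | intermediate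
10 | 2-[(1-{4-(benzyloxy)-3-[5,7-dimethoxy-2-(4-methoxyphenyl)-4-oxo-4H-chromen-8-yl]phenyl}ethenyl)oxy]-4,6-dimethoxybenzaldehyde | COc1ccc(-c2cc(=O)c3c(OC)cc(OC)c(-c4cc(C(=C)Oc5cc(OC)cc(OC)c5C=O)ccc4OCc6ccccc6)c3o2)cc1 | intermediate
11 | 8-{2-(benzyloxy)-5-[(2S)-5,7-dimethoxy-4-oxo-3,4-dihydro-2H-chromen-2-yl]phenyl}-5,7-dimethoxy-2-(4-methoxyphenyl)-4H-chromen-4-one | COc1ccc(-c2cc(=O)c3c(OC)cc(OC)c(-c4cc([C@@H]5CC(=O)c6c(OC)cc(OC)cc6O5)ccc4OCc7ccccc7)c3o2)cc1 | intermediate
12 | 5-hydroxy-8-{2-hydroxy-5-[(2S)-5-hydroxy-7-methoxy-4-oxo-3,4-dihydro-2H-chromen-2-yl]phenyl}-7-methoxy-2-(4-methoxyphenyl)-4H-chromen-4-one | COc1ccc(-c2cc(=O)c3c(O)cc(OC)c(-c4cc([C@@H]5CC(=O)c6c(O)cc(OC)cc6O5)ccc4O)c3o2)cc1 | target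

Total step count: 8. Longest linear sequence: 7 steps (steps 2 to 8, from 3).

Steps most likely to fail

Step 7 (proposed new method). What may go wrong: decarbonylation of the acyl rhodium hydride with loss of the catalyst as a carbonyl complex; hydride insertion in the opposite sense, leading to five-ring closure; acid-type attack of the enol ether on the aldehyde, leading towards a flavylium ion; or weak facial discrimination in the hydride transfer. The fallback uses known chemistry, sets out from 2 and comes back at 11; it makes the C2–aryl bond instead, by catalytic asymmetric conjugate addition to a chromone. Suzuki–Miyaura coupling of 2 with purchased [2-(benzyloxy)-5-chlorophenyl]boronic acid (OB(O)c1cc(Cl)ccc1OCc1ccccc1; Pd(PPh3)4, K2CO3, DME–H2O, the chloride staying untouched) should give 8-[2-(benzyloxy)-5-chlorophenyl]-5,7-dimethoxy-2-(4-methoxyphenyl)-4H-chromen-4-one F1. Borylation of the aryl chloride with B2(OH)4 (Pd(OAc)2, XPhos, KOAc, EtOH, 80 °C) should give {4-(benzyloxy)-3-[5,7-dimethoxy-2-(4-methoxyphenyl)-4-oxo-4H-chromen-8-yl]phenyl}boronic acid F2. The acceptor 5,7-dimethoxy-4H-chromen-4-one F3 is made by methylating purchased 5,7-dihydroxychromone (Oc1cc(O)c2c(=O)ccoc2c1; MeI, K2CO3, DMF). Conjugate addition of F2 to F3 with Pd(O2CCF3)2 and the antipode of the tert-butyl pyridine-oxazoline ligand that leads to the (2S) series (NH4PF6, H2O, ClCH2CH2Cl, 60 °C) is expected to give 11 without added base, so the new centre is not exposed to ring opening.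

Step 8. What may go wrong: Lewis-acid-induced opening of ring C of the flavanone (ionisation at C2 and loss of configuration) during the longer exposure that the flavone methyl ether needs, or cleavage of a non-chelated methyl ether. The fallback moves the slow cleavage ahead of the stereocentre; it sets out from 2, uses the boronate 9 of step 6, and comes back at 12. BCl3 (CH2Cl2, 0 °C) on 2 should give 5-hydroxy-8-iodo-7-methoxy-2-(4-methoxyphenyl)-4H-chromen-4-one F4. Coupling of F4 with 9 under the conditions of step 6 should give 2-[(1-{4-(benzyloxy)-3-[5-hydroxy-7-methoxy-2-(4-methoxyphenyl)-4-oxo-4H-chromen-8-yl]phenyl}ethenyl)oxy]-4,6-dimethoxybenzaldehyde F5. Hydroacylation as in step 7 should give 8-{2-(benzyloxy)-5-[(2S)-5,7-dimethoxy-4-oxo-3,4-dihydro-2H-chromen-2-yl]phenyl}-5-hydroxy-7-methoxy-2-(4-methoxyphenyl)-4H-chromen-4-one F6. A short treatment of F6 with BCl3 and C6HMe5 kept between −78 and −40 °C then only has to remove the benzyl group and the flavanone peri methyl group to reach 12.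

Step 6. What may go wrong: protodeboronation and homocoupling of the electron-rich boronate formed in the flask while transmetalation onto the hindered C8–palladium centre is slow. The fallback sets out from 8 and comes back at 10; it replaces boron by tin and works without base. Stannylation of 8 (Me3SnSnMe3, Pd(PPh3)4, toluene, 100 °C) should give 2-({1-[4-(benzyloxy)-3-(trimethylstannyl)phenyl]ethenyl}oxy)-4,6-dimethoxybenzaldehyde F7. Stille coupling of F7 with 2 (Pd(PPh3)4, CuI, CsF, DMF, 60 °C) should give 10.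

Further compounds
F1 | step 7 | 8-[2-(benzyloxy)-5-chlorophenyl]-5,7-dimethoxy-2-(4-methoxyphenyl)-4H-chromen-4-one | COc1ccc(-c2cc(=O)c3c(OC)cc(OC)c(-c4cc(Cl)ccc4OCc5ccccc5)c3o2)cc1
F2 | step 7 | {4-(benzyloxy)-3-[5,7-dimethoxy-2-(4-methoxyphenyl)-4-oxo-4H-chromen-8-yl]phenyl}boronic acid | COc1ccc(-c2cc(=O)c3c(OC)cc(OC)c(-c4cc(B(O)O)ccc4OCc5ccccc5)c3o2)cc1
F3 | step 7 | 5,7-dimethoxy-4H-chromen-4-one | COc1cc(OC)c2c(=O)ccoc2c1
F4 | step 8 | 5-hydroxy-8-iodo-7-methoxy-2-(4-methoxyphenyl)-4H-chromen-4-one | COc1ccc(-c2cc(=O)c3c(O)cc(OC)c(I)c3o2)cc1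
F5 | step 8 | 2-[(1-{4-(benzyloxy)-3-[5-hydroxy-7-methoxy-2-(4-methoxyphenyl)-4-oxo-4H-chromen-8-yl]phenyl}ethenyl)oxy]-4,6-dimethoxybenzaldehyde | COc1ccc(-c2cc(=O)c3c(O)cc(OC)c(-c4cc(C(=C)Oc5cc(OC)cc(OC)c5C=O)ccc4OCc6ccccc6)c3o2)cc1
F6 | step 8 | 8-{2-(benzyloxy)-5-[(2S)-5,7-dimethoxy-4-oxo-3,4-dihydro-2H-chromen-2-yl]phenyl}-5-hydroxy-7-methoxy-2-(4-methoxyphenyl)-4H-chromen-4-one | COc1ccc(-c2cc(=O)c3c(O)cc(OC)c(-c4cc([C@@H]5CC(=O)c6c(OC)cc(OC)cc6O5)ccc4OCc7ccccc7)c3o2)cc1
F7 | step 6 | 2-({1-[4-(benzyloxy)-3-(trimethylstannyl)phenyl]ethenyl}oxy)-4,6-dimethoxybenzaldehyde | COc1cc(OC)c(C=O)c(OC(=C)c2ccc(OCc3ccccc3)c([Sn](C)(C)C)c2)c1
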